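**Plan**

- Retrosynthetic cuts, in order: the six O-protecting groups; the C6–vinyl bond (Heck); the C3–C3a bond of the dihydrofuran ring (key ring closure); the O1–C2 aryl ether bond; the aryl–CH2 bond of a deoxybenzoin.
- Forward: ketone α-arylation gives the deoxybenzoin, then α-bromination, etherification with an iodophenol, dynamic kinetic reduction, closure of the dihydrofuran ring onto the benzo ring, attachment of the styryl arm, deprotection.
- Enabling feature: C3 is benzylic to the 3,5-dioxygenated ring and lies five atoms from C3a across the O1–C2 ether, so excising a hydroxyl on C3 gives a planar radical that can only reach the ortho carbons of the benzo ring. An iodine placed on C3a, the carbon between the C4 and C7a oxygens, decides between C3a and C7.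
- Stereochemistry: C2 comes from catalyst control in the dynamic kinetic transfer hydrogenation of a configurationally labile α-aryloxy ketone. C3 is set in the key step under control of C2 (trans), from either C3–OH epimer.

Key step: step 9

Assumption: in step 8 the (S,S) catalyst is taken to select the (2R) ketone and give the (1R,2R) alcohol, as it does in the reduction of benzoin to (R,R)-hydrobenzoin; if the sense proved opposite, the (R,R) catalyst would be used.

**Step 1**
Reactants: 1 1-(3,5-dihydroxyphenyl)ethan-1-one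
Product: 2 1-[3,5-bis(methoxymethoxy)phenyl]ethan-1-one
Conditions: MOMCl (2.5 equiv), iPr2NEt, CH2Cl2/DMF, 0 °C to rt
Reagents that add atoms: chloromethyl methyl ether (MOMCl), COCCl
Why: Williamson-type O-alkylation (acetal formation) of both phenols, with the methyl ketone untouched by the amine base.

**Step 2**
Reactants: 3 4-bromobenzene-1,2-diol
Product: 4 4-bromo-1,2-bis(methoxymethoxy)benzene
Conditions: MOMCl (2.5 equiv), iPr2NEt, CH2Cl2, 0 °C to rt
Reagents that add atoms: chloromethyl methyl ether (MOMCl), COCCl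
Why: Williamson-type O-alkylation of both catechol hydroxyls, giving an acid-labile protection that matches the end game.

**Step 3**
Reactants: 2 1-[3,5-bis(methoxymethoxy)phenyl]ethan-1-one; 4 4-bromo-1,2-bis(methoxymethoxy)benzene
Product: 5 2-[3,4-bis(methoxymethoxy)phenyl]-1-[3,5-bis(methoxymethoxy)phenyl]ethan-1-one
Conditions: Pd2(dba)3 (cat.), Xantphos, NaOtBu, THF, 70 °C
Reagents that add atoms: none
Why: Palladium-catalyzed ketone α-arylation (Buchwald–Hartwig type), in which the sodium enolate of 2 couples with the arylpalladium bromide from 4 and the more acidic, more hindered product enolate should resist a second arylation.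

**Step 4**
Reactants: 5 2-[3,4-bis(methoxymethoxy)phenyl]-1-[3,5-bis(methoxymethoxy)phenyl]ethan-1-one
Product: 7 2-bromo-2-[3,4-bis(methoxymethoxy)phenyl]-1-[3,5-bis(methoxymethoxy)phenyl]ethan-1-one (racemic), via trimethylsilyl enol ether 6 (not isolated)
Conditions: LiHMDS, THF, −78 °C; TMSCl; then NBS, −78 to 0 °C
Reagents that add atoms: N-bromosuccinimide, O=C1CCC(=O)N1Br
Why: Enolization at the only enolizable carbon, silylation and electrophilic bromination of the silyl enol ether avoid acid and ring bromination of the MOM-protected arenes, and no stereocontrol is sought because this center is equilibrated in step 8.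

**Step 5**
Reactants: 8 5-chlorobenzene-1,3-diol
Product: 9 5-chloro-2-iodobenzene-1,3-diol
Conditions: I2, NaHCO3, H2O, 0 °C to rt
Reagents that add atoms: iodine, II
Why: Electrophilic aromatic iodination in aqueous bicarbonate, which for resorcinols places iodine on the carbon between the two hydroxyls, here also the only activated position not flanked by chlorine.

**Step 6**
Reactants: 9 5-chloro-2-iodobenzene-1,3-diol
Product: 10 5-chloro-2-iodo-3-(methoxymethoxy)phenol
Conditions: MOMCl (1.0 equiv), iPr2NEt (1.1 equiv), THF, 0 °C; chromatography, recovered 9 recycled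
Reagents that add atoms: chloromethyl methyl ether (MOMCl), COCCl
Why: Statistical Williamson-type mono-alkylation of one of two equivalent phenols, done on the cheap fragment so that the later coupling with 7 is clean.

**Step 7**
Reactants: 10 5-chloro-2-iodo-3-(methoxymethoxy)phenol; 7 2-bromo-2-[3,4-bis(methoxymethoxy)phenyl]-1-[3,5-bis(methoxymethoxy)phenyl]ethan-1-one
Product: 11 2-[3,4-bis(methoxymethoxy)phenyl]-1-[3,5-bis(methoxymethoxy)phenyl]-2-[5-chloro-2-iodo-3-(methoxymethoxy)phenoxy]ethan-1-one (racemic)
Conditions: K2CO3, acetone, rt to 40 °C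
Reagents that add atoms: none
Why: Williamson ether synthesis by SN2 displacement of the doubly activated (benzylic, α-keto) bromide by the phenoxide of 10, which forms the O1–C2 bond.

**Step 8**
Reactants: 11 2-[3,4-bis(methoxymethoxy)phenyl]-1-[3,5-bis(methoxymethoxy)phenyl]-2-[5-chloro-2-iodo-3-(methoxymethoxy)phenoxy]ethan-1-one
Product: 12 (1R,2R)-2-[3,4-bis(methoxymethoxy)phenyl]-1-[3,5-bis(methoxymethoxy)phenyl]-2-[5-chloro-2-iodo-3-(methoxymethoxy)phenoxy]ethan-1-ol
Conditions: RuCl[(S,S)-TsDPEN](p-cymene) (cat.), HCO2H/Et3N (1:1), DMF, 40 °C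
Reagents that add atoms: none
Why: Noyori–Ikariya asymmetric transfer hydrogenation under dynamic kinetic resolution, in which C2 (benzylic, α to the ketone, bearing the aryloxy group) racemizes through the enol in the amine-rich medium while the catalyst should reduce the (2R) ketone faster and set C1 by its usual facial preference for aryl ketones; the C2-epimeric diastereomer is to be removed by chromatography.

**Step 9**
Reactants: 12 (1R,2R)-2-[3,4-bis(methoxymethoxy)phenyl]-1-[3,5-bis(methoxymethoxy)phenyl]-2-[5-chloro-2-iodo-3-(methoxymethoxy)phenoxy]ethan-1-ol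
Product: 14 (2S,3S)-2-[3,4-bis(methoxymethoxy)phenyl]-3-[3,5-bis(methoxymethoxy)phenyl]-6-chloro-4-(methoxymethoxy)-2,3-dihydro-1-benzofuran, via benzoxazoline adduct 13 (not isolated)
Conditions: 5,7-di-tert-butyl-3-phenyl-1,3-benzoxazol-3-ium tetrafluoroborate (1.2 equiv), pyridine, MTBE, rt; then [Ir(ppy)2(dtbbpy)]PF6 (cat.), NiBr2(dtbbpy) (cat.), quinuclidine, DMA/MTBE (high dilution), 450 nm LEDs, rt (ppy = 2-phenylpyridinato, dtbbpy = 4,4'-di-tert-butyl-2,2'-bipyridine)
Reagents that add atoms: none
Why: The alcohol condenses with the benzoxazolium salt to aminal 13; the photoexcited iridium complex oxidizes 13 at nitrogen, quinuclidine removes the aminal proton, and β-scission of the C3–O bond releases the planar benzylic C3 radical and the benzoxazolone, while zerovalent nickel inserts into the C3a–I bond and captures the radical as a six-membered aryl(alkyl) trivalent nickelacycle (Ni, C3, C2, O1, C7a, C3a) that forms C3a–C3 by reductive elimination. The closest known reaction type is the nickel/photoredox deoxygenative arylation of alcohols with aryl halides through benzoxazolium activation, here run intramolecularly. The dihydrofuran ring closes as a five-membered ring in the 5-exo sense, the C3 radical joining the nickel-bearing C3a, with no endocyclic alkene involved. C3 is set by C2: radical capture by nickel is reversible, and the nickelacycle with the C2 and C3 aryl groups trans (both pseudo-equatorial) should eliminate preferentially, so 12 and any (1S,2R) epimer carried with it converge on the (2S,3S) trans product while C2 is not touched. The step needs closure at C3a and not at C7, which the iodine placed between the two ring oxygens secures; it needs C–I to react before the C6–Cl bond, which the weaker C–I bond and the room-temperature nickel/bipyridine system secure; and it needs ring closure to outrun β-scission of the aryloxy group, which the intramolecular capture favors.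

**Step 10**
Reactants: 14 (2S,3S)-2-[3,4-bis(methoxymethoxy)phenyl]-3-[3,5-bis(methoxymethoxy)phenyl]-6-chloro-4-(methoxymethoxy)-2,3-dihydro-1-benzofuran; 15 4-ethenyl-2-methoxyphenyl acetate
Product: 16 4-[(E)-2-{(2S,3S)-2-[3,4-bis(methoxymethoxy)phenyl]-3-[3,5-bis(methoxymethoxy)phenyl]-4-(methoxymethoxy)-2,3-dihydro-1-benzofuran-6-yl}ethenyl]-2-methoxyphenyl acetate
Conditions: Pd2(dba)3 (cat.), [HP(t-Bu)3]BF4, Cy2NMe, 1,4-dioxane, 100 °C
Reagents that add atoms: none
Why: Mizoroki–Heck reaction of the unhindered aryl chloride with the styrene, using the bulky electron-rich phosphine needed for C–Cl oxidative addition to zerovalent palladium, where syn-insertion and syn-β-hydride elimination should give the (E)-stilbene and C2 and C3 are not involved.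

**Step 11**
Reactants: 16 4-[(E)-2-{(2S,3S)-2-[3,4-bis(methoxymethoxy)phenyl]-3-[3,5-bis(methoxymethoxy)phenyl]-4-(methoxymethoxy)-2,3-dihydro-1-benzofuran-6-yl}ethenyl]-2-methoxyphenyl acetate
Product: 17 5-[(2S,3S)-2-(3,4-dihydroxyphenyl)-4-hydroxy-6-[(E)-2-(4-hydroxy-3-methoxyphenyl)ethenyl]-2,3-dihydro-1-benzofuran-3-yl]benzene-1,3-diol (CNP0199755.1)
Conditions: HCl (from AcCl) in MeOH/THF, degassed, 40 °C
Reagents that add atoms: none
Why: Acid-catalyzed acetal methanolysis of the five MOM ethers together with transesterification of the aryl acetate, under which the aryl methyl ether, the stilbene and C3 are inert and C2 can at most open and reclose reversibly at O1–C2, which returns the more stable trans isomer.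

**Compound list**

1 | 1-(3,5-dihydroxyphenyl)ethan-1-one | CC(=O)c1cc(O)cc(O)c1 | starting material
2 | 1-[3,5-bis(methoxymethoxy)phenyl]ethan-1-one | CC(=O)c1cc(OCOC)cc(OCOC)c1 | intermediate
3 | 4-bromobenzene-1,2-diol | Oc1ccc(Br)cc1O | starting material
4 | 4-bromo-1,2-bis(methoxymethoxy)benzene | COCOc1ccc(Br)cc1OCOC | intermediate
5 | 2-[3,4-bis(methoxymethoxy)phenyl]-1-[3,5-bis(methoxymethoxy)phenyl]ethan-1-one | COCOc1cc(OCOC)cc(c1)C(=O)Cc1ccc(OCOC)c(OCOC)c1 | intermediate
6 | {(Z)-2-[3,4-bis(methoxymethoxy)phenyl]-1-[3,5-bis(methoxymethoxy)phenyl]ethenyl}oxy(trimethyl)silane | COCOc1cc(OCOC)cc(c1)/C(O[Si](C)(C)C)=C/c1ccc(OCOC)c(OCOC)c1 | intermediate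
7 | 2-bromo-2-[3,4-bis(methoxymethoxy)phenyl]-1-[3,5-bis(methoxymethoxy)phenyl]ethan-1-one (racemic) | COCOc1cc(OCOC)cc(c1)C(=O)C(Br)c1ccc(OCOC)c(OCOC)c1 | intermediate
8 | 5-chlorobenzene-1,3-diol | Oc1cc(O)cc(Cl)c1 | starting material
9 | 5-chloro-2-iodobenzene-1,3-diol | Oc1cc(Cl)cc(O)c1I | intermediate
10 | 5-chloro-2-iodo-3-(methoxymethoxy)phenol | COCOc1cc(Cl)cc(O)c1I | intermediate
11 | 2-[3,4-bis(methoxymethoxy)phenyl]-1-[3,5-bis(methoxymethoxy)phenyl]-2-[5-chloro-2-iodo-3-(methoxymethoxy)phenoxy]ethan-1-one (racemic) | COCOc1cc(Cl)cc(OC(C(=O)c2cc(OCOC)cc(OCOC)c2)c2ccc(OCOC)c(OCOC)c2)c1I | intermediate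
12 | (1R,2R)-2-[3,4-bis(methoxymethoxy)phenyl]-1-[3,5-bis(methoxymethoxy)phenyl]-2-[5-chloro-2-iodo-3-(methoxymethoxy)phenoxy]ethan-1-ol | COCOc1cc(Cl)cc(O[C@H](c2ccc(OCOC)c(OCOC)c2)[C@H](O)c2cc(OCOC)cc(OCOC)c2)c1I | intermediate
13 | 2-{(1R,2R)-2-[3,4-bis(methoxymethoxy)phenyl]-1-[3,5-bis(methoxymethoxy)phenyl]-2-[5-chloro-2-iodo-3-(methoxymethoxy)phenoxy]ethoxy}-5,7-di-tert-butyl-3-phenyl-2,3-dihydro-1,3-benzoxazole (mixture at the aminal carbon) | COCOc1cc(Cl)cc(O[C@H](c2ccc(OCOC)c(OCOC)c2)[C@H](OC2Oc3c(cc(cc3C(C)(C)C)C(C)(C)C)N2c2ccccc2)c2cc(OCOC)cc(OCOC)c2)c1I | intermediate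
14 | (2S,3S)-2-[3,4-bis(methoxymethoxy)phenyl]-3-[3,5-bis(methoxymethoxy)phenyl]-6-chloro-4-(methoxymethoxy)-2,3-dihydro-1-benzofuran | Clc1cc(OCOC)c2c(c1)O[C@H](c1ccc(OCOC)c(OCOC)c1)[C@H]2c1cc(OCOC)cc(OCOC)c1 | intermediate
15 | 4-ethenyl-2-methoxyphenyl acetate | CC(=O)Oc1ccc(C=C)cc1OC | starting material
16 | 4-[(E)-2-{(2S,3S)-2-[3,4-bis(methoxymethoxy)phenyl]-3-[3,5-bis(methoxymethoxy)phenyl]-4-(methoxymethoxy)-2,3-dihydro-1-benzofuran-6-yl}ethenyl]-2-methoxyphenyl acetate | COc1cc(/C=C/c2cc(OCOC)c3c(c2)O[C@H](c2ccc(OCOC)c(OCOC)c2)[C@H]3c2cc(OCOC)cc(OCOC)c2)ccc1OC(C)=O | intermediate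
17 | 5-[(2S,3S)-2-(3,4-dihydroxyphenyl)-4-hydroxy-6-[(E)-2-(4-hydroxy-3-methoxyphenyl)ethenyl]-2,3-dihydro-1-benzofuran-3-yl]benzene-1,3-diol | COc1cc(/C=C/c2cc(O)c3c(c2)O[C@H](c2ccc(O)c(O)c2)[C@H]3c2cc(O)cc(O)c2)ccc1O | target

**Step count and risks**

Total step count: 11. Longest linear sequence: 8 steps (steps 1, 3, 4, 7, 8, 9, 10, 11).

Steps most likely to fail:

Step 9. Nickel may insert too slowly into the doubly ortho-substituted C–I bond, so that the C3 radical is reduced or loses the aryloxy group by β-scission; the trans preference of the ring closure may also be incomplete, in which case the cis isomer must be removed before any acid is applied. The fallback sets out from 12. Appel chlorination (PPh3, N-chlorosuccinimide, THF, 0 °C) should give the benzylic chloride 1-{(1R)-1-[3,4-bis(methoxymethoxy)phenyl]-2-chloro-2-[3,5-bis(methoxymethoxy)phenyl]ethoxy}-5-chloro-2-iodo-3-(methoxymethoxy)benzene F1, as either epimer at the chlorine-bearing carbon. A thermal nickel-catalyzed reductive cross-electrophile coupling of the aryl iodide with this secondary benzylic chloride (NiBr2·diglyme, dtbbpy, Mn powder, DMA, rt, high dilution) generates the same planar C3 radical by halogen abstraction without light and should come back to the route at 14.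

Step 8. Racemization of C2 may be too slow relative to reduction, or the preference between the two ketone enantiomers may be low, which would leave C2-epimeric alcohol that leads to the enantiomer of the target. The fallback sets out from 11 and replaces the dynamic process by a classical resolution. Reduction with NaBH4 (MeOH/THF, 0 °C) should give the racemic alcohol 2-[3,4-bis(methoxymethoxy)phenyl]-1-[3,5-bis(methoxymethoxy)phenyl]-2-[5-chloro-2-iodo-3-(methoxymethoxy)phenoxy]ethan-1-ol F2. Esterification with (S)-2-methoxy-2-phenylacetic acid (DCC, DMAP, CH2Cl2) and separation of the diastereomeric esters on silica should give (1R,2R)-2-[3,4-bis(methoxymethoxy)phenyl]-1-[3,5-bis(methoxymethoxy)phenyl]-2-[5-chloro-2-iodo-3-(methoxymethoxy)phenoxy]ethyl (2S)-2-methoxy-2-phenylacetate F3. Methanolysis (K2CO3, MeOH, rt) comes back to the route at 12.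

Step 10. Oxidative addition of zerovalent palladium to the electron-rich aryl chloride may be sluggish, and at the temperature needed the styrene may oligomerize or lose its acetate. The fallback sets out from 14 and builds the alkene in two separate events. Suzuki–Miyaura coupling with potassium vinyltrifluoroborate (Pd(OAc)2, RuPhos, Cs2CO3, THF/H2O, 85 °C) should give (2S,3S)-2-[3,4-bis(methoxymethoxy)phenyl]-3-[3,5-bis(methoxymethoxy)phenyl]-6-ethenyl-4-(methoxymethoxy)-2,3-dihydro-1-benzofuran F4. Olefin cross-metathesis of F4 with an excess of 15 (second-generation Grubbs catalyst, CH2Cl2, 40 °C) should give the (E)-stilbene and come back to the route at 16.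

**Further compounds**

F1 | step 9 | 1-{(1R)-1-[3,4-bis(methoxymethoxy)phenyl]-2-chloro-2-[3,5-bis(methoxymethoxy)phenyl]ethoxy}-5-chloro-2-iodo-3-(methoxymethoxy)benzene | COCOc1cc(Cl)cc(O[C@H](c2ccc(OCOC)c(OCOC)c2)C(Cl)c2cc(OCOC)cc(OCOC)c2)c1I
F2 | step 8 | 2-[3,4-bis(methoxymethoxy)phenyl]-1-[3,5-bis(methoxymethoxy)phenyl]-2-[5-chloro-2-iodo-3-(methoxymethoxy)phenoxy]ethan-1-ol (racemic) | COCOc1cc(Cl)cc(OC(c2ccc(OCOC)c(OCOC)c2)C(O)c2cc(OCOC)cc(OCOC)c2)c1I
F3 | step 8 | (1R,2R)-2-[3,4-bis(methoxymethoxy)phenyl]-1-[3,5-bis(methoxymethoxy)phenyl]-2-[5-chloro-2-iodo-3-(methoxymethoxy)phenoxy]ethyl (2S)-2-methoxy-2-phenylacetate | COCOc1cc(Cl)cc(O[C@H](c2ccc(OCOC)c(OCOC)c2)[C@H](OC(=O)[C@@H](OC)c2ccccc2)c2cc(OCOC)cc(OCOC)c2)c1I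
F4 | step 10 | (2S,3S)-2-[3,4-bis(methoxymethoxy)phenyl]-3-[3,5-bis(methoxymethoxy)phenyl]-6-ethenyl-4-(methoxymethoxy)-2,3-dihydro-1-benzofuran | C=Cc1cc(OCOC)c2c(c1)O[C@H](c1ccc(OCOC)c(OCOC)c1)[C@H]2c1cc(OCOC)cc(OCOC)c1
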